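The data stem from a simulated flask with made-up constants; noise was put on by code.

80.0% is the ceiling of the flask noon and 62.5% that of the flask midnight, a ceiling being, where Z is the smaller charge, the Z charged over the Q charged. We read it from the runs. In the readings X and Q add up to about the charge, and epsilon stops at 34.7% of its Q against 34.8% from its Z. So one Z goes per Q turned into X, and Z is the limiting reagent in both flasks.

| setting | zeta | beta | delta | epsilon | noon | midnight |
|---|---|---|---|---|---|---|
| Q | 0.10 M | 0.10 M | 0.10 M | 0.23 M | 0.10 M | 0.40 M |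
| Z | 0.072 M | 0.14 M | 0.24 M | 0.080 M | 0.0800 M | 0.250 M |
| remark | run made earlier | run made earlier | run made earlier | run made earlier |  |  |
| time |  |  |  |  | 8.0 h | 8.0 h |

| run | time / h | X / % | Q / % |
|---|---|---|---|
| zeta | 1.00 | 38.4 | 62.0 |
| zeta | 2.50 | 60.5 | 39.3 |
| zeta | 3.00 | 62.8 | 36.6 |
| zeta | 5.00 | 68.3 | 31.8 |
| zeta | 6.00 | 69.4 | 30.2 |
| beta | 0.500 | 53.0 | 47.1 |
| beta | 1.33 | 88.0 | 12.1 |
| beta | 2.50 | 95.4 | 3.5 |
| beta | 4.00 | 98.7 | 0.7 |
| beta | 6.00 | 100.0 | 0.3 |
| delta | 0.500 | 93.7 | 6.2 |
| delta | 1.33 | 100.0 | 0.1 |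
| delta | 2.50 | 99.7 | 0 |
| delta | 4.00 | 100.4 | 0 |
| delta | 6.00 | 100.0 | 0 |
| epsilon | 0.500 | 23.5 | 76.1 |
| epsilon | 1.33 | 33.1 | 67.6 |
| epsilon | 2.50 | 34.5 | 65.8 |
| epsilon | 4.00 | 34.5 | 65.2 |
| epsilon | 6.00 | 34.7 | 65.2 |

(each reading ± 0.3 percentage points)

- a reading or a percentage of X counts all its forms, free or not

- which of the two ends with the higher amount of X, in percent of the Q charged ("neither" if they lie within 2 percentage points) (noon / midnight / neither)
- X at the end, in percent of the Q charged, noon
- X at the end, in percent of the Q charged, midnight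

Does noon get near its ceiling in 8.0 h? We follow the rate r = k[Q][Z], with k the second-order constant. The tail of zeta, where Z is low as it will be late in noon, gives a reading of k = 0.213 M⁻¹ min⁻¹. On this law we reckon the start of noon at 0.102 M h⁻¹. Two factors slow it. The Q factor stops at 20.0% of its start, while the Z factor keeps falling, so late in the run the decay is pseudo-first-order.

The quantity to carry is the closing number N, which is k times the difference of the two charges times the time. It counts the e-foldings of the late decay. On this law, with Q the larger charge, a large N puts a flask close to its ceiling. Noon has N = 2.04 and midnight 15.3. The integrated law leaves noon 2.3 percentage points under its ceiling. By then the reckoned Q factor is 22.3% and the reckoned Z factor 2.90%, so on this law the rate is down by a factor of 155. Our reckoning is 77.7% for noon and the ceiling for midnight, a lead for noon.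

The forecast, taking k as 13 because “the slowest value is enough here”, says noon, with 78% (76% to 79.7%) and 62.3% (60.5% to 63%).

The flask gives noon, at 77.9% against 62.5%.

    Q + Z + D → X + 2 D (k = 20.0 M⁻² min⁻¹)
    Q + Z → X + D (k = 0.00300 M⁻¹ min⁻¹)
    Z + X ⇌ L, settled at all times (K = 83.0 M⁻¹)

Midnight has come to rest at its ceiling: ten times the time leaves 62.5%. A neighbouring flask, midnight with 1.0 M of Q, has N = 76.5 and a ceiling of 25.0%, and it ends at 25.0%. Noon, with N = 2.04, stands 2.1 points under its ceiling, with 0.35% of its Z free at 8.00 h. Ten times the time raises its N to 20.4 and its X by 2.1 points, to 80.0%.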